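The numbers were chosen freely; the result is computed.

**The rule.** The constants give target a road that takes no reagent and side product a road that takes it twice: intermediate B goes on at 0.0019 min⁻¹, while intermediate A forms with one reagent and meets a second at 0.55 M⁻¹ min⁻¹. Intermediate B falls back far faster than it goes on, and intermediate A is lost without reagent at 0.127 min⁻¹, faster than full-charge reagent takes it, at 0.0413 min⁻¹. So side product is close to second order in reagent, and target is zero order in it. Free starting material stands in both rates, so the dormant form cancels from their ratio, the selectivity factor. With intermediate B held at its equilibrium with starting material and intermediate A steady, the two rates match at 0.0358 M: this is the crossover reagent, the concentration at which target and side product are made equally fast.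

    starting material + reagent ⇌ intermediate A (K1 = 20 M⁻¹, k1 = 0.34 M⁻¹ min⁻¹)
    starting material ⇌ intermediate B (K2 = 0.86, k2 = 0.015 min⁻¹)
    reagent + intermediate A → side product (k3 = 0.55 M⁻¹ min⁻¹)
    intermediate A → intermediate C (k4 = 0.11 min⁻¹)
    intermediate B → target (k5 = 0.0019 min⁻¹)
    reagent + intermediate C ⇌ intermediate D (K6 = 430 M⁻¹, k6 = 0.090 M⁻¹ min⁻¹)
    target → over-reaction product (k7 = 1.1 × 10⁻⁴ min⁻¹)
    starting material ⇌ dormant form (K8 = 1.7, k8 = 0.35 min⁻¹)

the same everywhere: starting material 0.050 M
- amber: reagent 1.50 equiv; a single well-mixed tank run continuously and read at steady state, 6.00 h in it on average
- blue: reagent 1.50 equiv (fed, over 1.60 h); all but reagent at the start; reagent goes in evenly over 1.60 h, the run ends at 2.0 h; time 2.0 h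
- red: reagent 1.50 equiv; a single well-mixed tank run continuously and read at steady state, 2.0 h in it on average
- violet: reagent 1.50 equiv; a closed flask charged with all of it at once and left for 2.0 h; time 2.0 h

* the set-up with the highest share of target in all that became target or side product, at the outlet or at the end ("none" if the first two lie within 2 percentage points) (amber / blue / red / violet / none)
* share of target in all that became target or side product, at the outlet or at the end, amber
* share of target in all that became target or side product, at the outlet or at the end, blue
* share of target in all that became target or side product, at the outlet or at the end, red
* share of target in all that became target or side product, at the outlet or at the end, violet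

- the stated concentrations are those of everything mixed, before any reaction; amounts are the same in each set-up
- the feed brings no volume worth counting
- the share counts what is present at the end, not what went on to other products
- run time (blue): 2.0 h

**The choice.** Violet starts at 0.0750 M, twice the crossover, and holding that level gives 20.7%. For blue I guess a working level of 0.0500 M; that gives 35.1%. In the tanks, intermediate B also leaves with the outflow and target slowly goes on, so I count both. A rough hand balance puts reagent near 0.0375 M in amber, close to the crossover, and near 0.0500 M in red. These levels give 41.0% for amber and 25.1% for red. I would run amber.

**The forecast.** The forecast names amber, with 44% for amber, 36% for blue, 26.4% for red and 20.5% for violet, and for blue it cites “low early reagent”.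

**The result.** The flasks give amber as best, with 44.1% for amber, 36.8% for blue, 26.6% for red and 20.5% for violet.

**Against crossover.** In violet, reagent after 2.00 h still stands at 56.4% of its charge, which is 0.0423 M, above the crossover. In blue it reads 53.9% of its charge after 1.00 h and 72.1% after 2.00 h, which is 0.0541 M, also above the crossover.

**A neighbour.** The neighbour of violet charged with 6.00 equiv starts at 0.300 M, which is 8.38 times the crossover, and at that level the rule gives a share of 2.76%. The computed share in that neighbour is 2.42%.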